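**Retrosynthetic overview**
1. Target 25 ⇐ epoxy-ene 23: ring C and the oxolane bridge (C8–C27 and C14–O) are made together by a visible-light titanocene/photoredox epoxide–alkene annulation.
2. 23 ⇐ 19 + 21: the C11–C12 bond comes from an alkyl–alkyl Negishi coupling of two C15 drimane bromides.
3. 19 and 21 ⇐ keto bromide 18 ⇐ diol 16: rings A/B and D/E are the same bicycle, built once by titanocene-mediated radical bicyclisation of epoxide 14.
4. 14 ⇐ sulfone 8 + epoxy alcohol 3: sulfone alkylation joins a geraniol-derived C10 unit to a C5 unit from methyl (R)-glycidate, the only purchased stereocentre.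
5. Ring order: A then B in one cascade (used for both halves), then ring C and the ether ring together in the last step.

Assumption: drimane numbering is used for the C15 halves (C11 on C9, C12 exocyclic on C8) and onocerane/serratane numbering for the C30 compounds; methyl (R)-glycidate and geraniol are taken as purchasable.

**Route**

Step 1
Reactants: 1 methyl (2R)-oxirane-2-carboxylate
Product: 3 2-[(2R)-oxiran-2-yl]propan-2-ol, via epoxy methyl ketone 2 (not isolated)
Conditions: MeMgCl (2.2 equiv), THF, −78 to −20 °C; then H2O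
Reagents that add atoms: methylmagnesium chloride, C[Mg]Cl
Why: Double Grignard addition to the ester is faster than epoxide opening at low temperature and does not touch the stereocentre, which is carried over unchanged.

Step 2
Reactants: 4 geraniol
Product: 5 geranyl tert-butyldimethylsilyl ether
Conditions: TBSCl, imidazole, DMF, rt
Reagents that add atoms: tert-butyldimethylsilyl chloride, CC(C)(C)[Si](C)(C)Cl
Why: Standard silylation of a primary allylic alcohol gives a group that survives the organolithium and hydride steps ahead.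

Step 3
Reactants: 5 geranyl tert-butyldimethylsilyl ether
Product: 6 (2E,6E)-8-(tert-butyldimethylsilyloxy)-2,6-dimethylocta-2,6-dien-1-ol
Conditions: SeO2 (10 mol%), t-BuOOH (3 equiv), salicylic acid (10 mol%), CH2Cl2, rt
Reagents that add atoms: tert-butyl hydroperoxide, CC(C)(C)OO
Why: SeO2-catalysed allylic oxidation (ene reaction then [2,3]-shift) attacks the E-methyl of the more electron-rich distal alkene and gives the E-allylic alcohol.

Step 4
Reactants: 6 (2E,6E)-8-(tert-butyldimethylsilyloxy)-2,6-dimethylocta-2,6-dien-1-ol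
Product: 8 tert-butyl{[(2E,6E)-3,7-dimethyl-8-(phenylsulfonyl)octa-2,6-dien-1-yl]oxy}dimethylsilane, via allylic mesylate 7 (not isolated)
Conditions: MsCl, Et3N, CH2Cl2, −40 °C; then PhSO2Na, Bu4NI (cat.), DMF, rt
Reagents that add atoms: sodium benzenesulfinate, [Na+].[O-]S(=O)c1ccccc1
Why: Mesylation followed by SN2 S-alkylation of the sulfinate gives the allylic sulfone with the E-alkene retained.

Step 5
Reactants: 8 tert-butyl{[(2E,6E)-3,7-dimethyl-8-(phenylsulfonyl)octa-2,6-dien-1-yl]oxy}dimethylsilane; 3 2-[(2R)-oxiran-2-yl]propan-2-ol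
Product: 11 (3R,6E,10E)-12-(tert-butyldimethylsilyloxy)-2,6,10-trimethyl-5-(phenylsulfonyl)dodeca-6,10-diene-2,3-diol (both C5 epimers), via lithiated sulfone 9 (not isolated), via lithium alkoxide 10 (not isolated)
Conditions: n-BuLi (1.05 equiv per partner), THF/DMPU, −78 to 0 °C; then H2O
Reagents that add atoms: none
Why: Biellmann-type alkylation, in which the α-sulfonyl allyl anion opens the terminal epoxide at its CH2 carbon (α-attack of the sulfone), so the carbinol stereocentre from 3 is kept.

Step 6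
Reactants: 11 (3R,6E,10E)-12-(tert-butyldimethylsilyloxy)-2,6,10-trimethyl-5-(phenylsulfonyl)dodeca-6,10-diene-2,3-diol
Product: 12 (3R,6E,10E)-12-(tert-butyldimethylsilyloxy)-2,6,10-trimethyldodeca-6,10-diene-2,3-diol
Conditions: PdCl2(dppp) (5 mol%), LiBHEt3 (5 equiv), THF, 0 °C
Reagents that add atoms: none
Why: Palladium-catalysed hydride desulfonylation of the allylic sulfone (π-allyl intermediate on zerovalent palladium) removes the sulfonyl group without moving the alkene or changing its E geometry.

Step 7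
Reactants: 12 (3R,6E,10E)-12-(tert-butyldimethylsilyloxy)-2,6,10-trimethyldodeca-6,10-diene-2,3-diol
Product: 14 tert-butyl{[(2E,6E)-9-[(2S)-3,3-dimethyloxiran-2-yl]-3,7-dimethylnona-2,6-dien-1-yl]oxy}dimethylsilane, via secondary mesylate 13 (not isolated)
Conditions: MsCl, pyridine, CH2Cl2, 0 °C; then K2CO3, MeOH, rt
Reagents that add atoms: none
Why: Only the secondary hydroxyl is mesylated and the tertiary alkoxide closes the ring by intramolecular SN2 (Williamson) with inversion, turning the (3R)-diol into the (S)-epoxide.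

Step 8
Reactants: 14 tert-butyl{[(2E,6E)-9-[(2S)-3,3-dimethyloxiran-2-yl]-3,7-dimethylnona-2,6-dien-1-yl]oxy}dimethylsilane
Product: 16 drim-8(12)-ene-3β,11-diol (5α-H, 9α-H, 10β-methyl), via silyl ether 15 (not isolated)
Conditions: Cp2TiCl2 (2.2 equiv), Mn dust, THF, rt; 1 M HCl; then p-TsOH·H2O (5 mol%), MeOH, 0 °C
Reagents that add atoms: none
Why: Titanocene-mediated radical epoxypolyene bicyclisation (trivalent titanium opens the epoxide, 6-endo then 6-endo through a chair–chair array, β-hydrogen loss to the exocyclic alkene) sets C5, C9 and C10 from the epoxide stereocentre with 3β-OH equatorial, and acidic methanol then removes the silyl group.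

Step 9
Reactants: 16 drim-8(12)-ene-3β,11-diol
Product: 17 11-bromodrim-8(12)-en-3β-ol
Conditions: CBr4, PPh3, CH2Cl2, 0 °C
Reagents that add atoms: carbon tetrabromide, BrC(Br)(Br)Br
Why: The Appel reaction brominates the primary alcohol, while the secondary 3β-hydroxyl next to the gem-dimethyl carbon is too hindered for SN2.

Step 10
Reactants: 17 11-bromodrim-8(12)-en-3β-ol
Product: 18 11-bromodrim-8(12)-en-3-one
Conditions: Dess–Martin periodinane, CH2Cl2, rt
Reagents that add atoms: none
Why: Dess–Martin oxidation converts the secondary alcohol to the ketone under neutral conditions that leave the bromide and the exocyclic alkene alone.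

Step 11
Reactants: 18 11-bromodrim-8(12)-en-3-one
Product: 19 11-bromo-8α,12-epoxydriman-3-one
Conditions: mCPBA, NaHCO3, CH2Cl2, 0 °C
Reagents that add atoms: 3-chloroperoxybenzoic acid, OOC(=O)c1cccc(Cl)c1
Why: Prilezhaev epoxidation of the 1,1-disubstituted alkene from the open α face is much faster than Baeyer–Villiger oxidation of the hindered ketone, and the C8 configuration does not matter because C8 later becomes a radical.

Step 12
Reactants: 18 11-bromodrim-8(12)-en-3-one
Product: 21 (11-bromodrim-8(12)-en-3α-yloxy)trimethylsilane, via lithium 3α-alkoxide 20 (not isolated)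
Conditions: LiBH(s-Bu)3, THF, −78 °C; then TMSCl, −78 °C to rt
Reagents that add atoms: chlorotrimethylsilane, C[Si](C)(C)Cl
Why: The bulky trialkylborohydride attacks the 4,4-dimethyl-3-ketone along the equatorial trajectory to give the axial 3α-alkoxide (substrate control), which is silylated in the same flask.

Step 13
Reactants: 21 (11-bromodrim-8(12)-en-3α-yloxy)trimethylsilane (1.5 equiv); 19 11-bromo-8α,12-epoxydriman-3-one
Product: 23 8α,26-epoxy-21β-(trimethylsilyloxy)onocer-14(27)-en-3-one, via alkylzinc bromide 22 (not isolated)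
Conditions: 21, Zn dust, LiCl, THF, 50 °C; then 19, Ni(cod)2 (10 mol%), 2,6-bis(4,4-dimethyl-2-oxazolin-2-yl)pyridine (20 mol%), THF/DMA, rt
Reagents that add atoms: none
Why: Zinc insertion followed by nickel-catalysed alkyl–alkyl Negishi coupling forms C11–C12, because zerovalent nickel activates the β-branched bromide through a radical pathway and the organozinc tolerates the ketone, epoxide and silyl ether.

Step 14
Reactants: 23 8α,26-epoxy-21β-(trimethylsilyloxy)onocer-14(27)-en-3-one
Product: 25 14β,26-epoxy-21β-hydroxyserratan-3-one (CNP0211850.1), via silyl ether 24 (not isolated)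
Conditions: Cp2TiCl2 (10 mol%), 4CzIPN (2 mol%), Hantzsch ester (10 mol%), THF (0.01 M), blue LEDs (450 nm), 25 °C; then K2CO3 (cat.), MeOH
Reagents that add atoms: none
Why: Proposed new method: photoexcited 4CzIPN (primed by the Hantzsch ester) reduces Cp2TiCl2 to trivalent Cp2TiCl, which opens the 2,2-disubstituted epoxide to the tertiary C8 radical carrying the C26–O–Ti group; this radical adds 7-endo-trig to the terminal carbon (C27) of the 14(27)-methylene from the α face (the β face is blocked by the axial C10 methyl, so ring C is trans-fused to ring B and C26 ends up β), and the tertiary C14 radical then closes the C14–O bond either by homolytic substitution at the Ti–O bond or after oxidation by the 4CzIPN radical cation, which returns tetravalent titanium for the next photoreduction, so the process is redox-neutral, the low standing concentration of trivalent titanium disfavours premature radical trapping, and the one-carbon/two-atom bridge allows only the 14β-oxygen configuration; the closest known reactions are the titanocene-catalysed radical tetrahydrofuran synthesis from epoxy-alkenes (5-exo, fused products), titanocene-mediated 7-endo cyclisations of epoxypolyprenes and photoredox generation of trivalent titanocene, none of which has been shown for a 7-endo, bridge-forming epoxide–alkene [3+2] annulation.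

**Compound list**
1 | methyl (2R)-oxirane-2-carboxylate (methyl (R)-glycidate) | COC(=O)[C@H]1CO1 | starting material
2 | 1-[(2R)-oxiran-2-yl]ethan-1-one | CC(=O)[C@H]1CO1 | intermediate
3 | 2-[(2R)-oxiran-2-yl]propan-2-ol | CC(C)(O)[C@H]1CO1 | intermediate
4 | geraniol, (2E)-3,7-dimethylocta-2,6-dien-1-ol | CC(C)=CCC/C(C)=C/CO | starting material
5 | geranyl tert-butyldimethylsilyl ether | CC(C)=CCC/C(C)=C/CO[Si](C)(C)C(C)(C)C | intermediate
6 | (2E,6E)-8-(tert-butyldimethylsilyloxy)-2,6-dimethylocta-2,6-dien-1-ol | OC/C(C)=C/CC/C(C)=C/CO[Si](C)(C)C(C)(C)C | intermediate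
7 | methanesulfonate of 6 | CS(=O)(=O)OC/C(C)=C/CC/C(C)=C/CO[Si](C)(C)C(C)(C)C | intermediate
8 | tert-butyl{[(2E,6E)-3,7-dimethyl-8-(phenylsulfonyl)octa-2,6-dien-1-yl]oxy}dimethylsilane | O=S(=O)(C/C(C)=C/CC/C(C)=C/CO[Si](C)(C)C(C)(C)C)c1ccccc1 | intermediate
9 | 8-lithio derivative of sulfone 8 | [Li]C(/C(C)=C/CC/C(C)=C/CO[Si](C)(C)C(C)(C)C)S(=O)(=O)c1ccccc1 | intermediate
10 | lithium 2-[(2R)-oxiran-2-yl]propan-2-olate | [Li]OC(C)(C)[C@H]1CO1 | intermediate
11 | (3R,6E,10E)-12-(tert-butyldimethylsilyloxy)-2,6,10-trimethyl-5-(phenylsulfonyl)dodeca-6,10-diene-2,3-diol, both C5 epimers | CC(C)(O)[C@H](O)CC(/C(C)=C/CC/C(C)=C/CO[Si](C)(C)C(C)(C)C)S(=O)(=O)c1ccccc1 | intermediate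
12 | (3R,6E,10E)-12-(tert-butyldimethylsilyloxy)-2,6,10-trimethyldodeca-6,10-diene-2,3-diol | CC(C)(O)[C@H](O)CC/C(C)=C/CC/C(C)=C/CO[Si](C)(C)C(C)(C)C | intermediate
13 | 3-O-methanesulfonate of 12 | CC(C)(O)[C@H](OS(C)(=O)=O)CC/C(C)=C/CC/C(C)=C/CO[Si](C)(C)C(C)(C)C | intermediate
14 | (10S)-10,11-epoxy-(2E,6E)-farnesyl tert-butyldimethylsilyl ether | CC1(C)O[C@H]1CC/C(C)=C/CC/C(C)=C/CO[Si](C)(C)C(C)(C)C | intermediate
15 | 11-(tert-butyldimethylsilyloxy)drim-8(12)-en-3β-ol (5α-H, 9α-H, 10β-Me) | CC1(C)[C@@H](O)CC[C@@]2(C)[C@H]1CCC(=C)[C@@H]2CO[Si](C)(C)C(C)(C)C | intermediate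
16 | drim-8(12)-ene-3β,11-diol (3β-hydroxyalbicanol) | CC1(C)[C@@H](O)CC[C@@]2(C)[C@H]1CCC(=C)[C@@H]2CO | intermediate
17 | 11-bromodrim-8(12)-en-3β-ol | CC1(C)[C@@H](O)CC[C@@]2(C)[C@H]1CCC(=C)[C@@H]2CBr | intermediate
18 | 11-bromodrim-8(12)-en-3-one | CC1(C)C(=O)CC[C@@]2(C)[C@H]1CCC(=C)[C@@H]2CBr | intermediate
19 | 11-bromo-8α,12-epoxydriman-3-one | CC1(C)C(=O)CC[C@@]2(C)[C@H]1CC[C@]1(CO1)[C@@H]2CBr | intermediate
20 | lithium 11-bromodrim-8(12)-en-3α-olate | CC1(C)[C@H](O[Li])CC[C@@]2(C)[C@H]1CCC(=C)[C@@H]2CBr | intermediate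
21 | (11-bromodrim-8(12)-en-3α-yloxy)trimethylsilane | CC1(C)[C@H](O[Si](C)(C)C)CC[C@@]2(C)[C@H]1CCC(=C)[C@@H]2CBr | intermediate
22 | [3α-(trimethylsilyloxy)drim-8(12)-en-11-yl]zinc bromide | CC1(C)[C@H](O[Si](C)(C)C)CC[C@@]2(C)[C@H]1CCC(=C)[C@@H]2C[Zn]Br | intermediate
23 | 8α,26-epoxy-21β-(trimethylsilyloxy)onocer-14(27)-en-3-one | CC1(C)C(=O)CC[C@@]2(C)[C@H]1CC[C@]1(CO1)[C@@H]2CC[C@H]1C(=C)CC[C@H]2C(C)(C)[C@H](O[Si](C)(C)C)CC[C@]12C | intermediate
24 | 14β,26-epoxy-21β-(trimethylsilyloxy)serratan-3-one | CC1(C)C(=O)CC[C@@]2(C)[C@H]1CC[C@]13CO[C@@]4(CC[C@H]5C(C)(C)[C@H](O[Si](C)(C)C)CC[C@]5(C)[C@H]4CC[C@@H]12)C3 | intermediate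
25 | 14β,26-epoxy-21β-hydroxyserratan-3-one (CNP0211850.1) | CC1(C)C(=O)CC[C@@]2(C)[C@H]1CC[C@]13CO[C@@]4(CC[C@H]5C(C)(C)[C@H](O)CC[C@]5(C)[C@H]4CC[C@@H]12)C3 | target

**Summary**
Total step count: 14.
Longest linear sequence: 12 steps (geraniol 4 to 25 through steps 2–10, then 11 or 12, then 13 and 14).

**Steps most likely to fail, with fallbacks**

Step 14 (the proposed annulation). The likely failures are premature trapping of the C8 radical, or loss of a β-hydrogen from the C14 radical instead of C–O closure. The fallback uses known chemistry, sets out from 23 and comes back at 25. Compound 23 is treated with stoichiometric Cp2TiCl (from Cp2TiCl2 and Mn dust, THF, rt), a known titanocene-mediated 7-endo-trig radical cyclisation. The C14 radical is then trapped by a second trivalent titanium and loses a β-hydrogen, giving 26-hydroxy-21β-(trimethylsilyloxy)serrat-14-en-3-one F1, possibly with double-bond isomers that lead to the same C14 cation. Catalytic p-toluenesulfonic acid in CH2Cl2 then effects Markovnikov intramolecular hydroalkoxylation through the tertiary C14 cation. The bridge geometry again allows only the 14β-ether, and the silyl group is lost under the acid, giving 25.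

Step 13 (hindered sp3–sp3 Negishi coupling next to an acid-sensitive spiro-epoxide). The fallback is a zinc-free, polar union with the C3 oxidation moved after the coupling; it sets out from 17 and 21 and comes back at 23. Compound 17 is epoxidised (mCPBA, NaHCO3) to 11-bromo-8α,12-epoxydriman-3β-ol F2. Compound 21 is converted with Mg in THF into [3α-(trimethylsilyloxy)drim-8(12)-en-11-yl]magnesium bromide F3. F2 is deprotonated with MeMgCl and coupled with F3 under copper catalysis (Li2CuCl4, 5 mol%, THF, −20 to 0 °C; Kochi-type alkyl–alkyl coupling) to give 8α,26-epoxy-21β-(trimethylsilyloxy)onocer-14(27)-en-3β-ol F4. Dess–Martin oxidation of F4 gives 23.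

Step 5 (opening of an epoxide that carries a neighbouring lithium alkoxide by the sulfone anion). The fallback reverses the polarity of the C8–C9 bond formation; it sets out from 3 and 6 and comes back at 12. Epoxy alcohol 3 is opened at its terminal carbon with PhSO2Na (DMF/H2O, 60 °C) to give (2S)-3-methyl-1-(phenylsulfonyl)butane-2,3-diol F5. Alcohol 6 is converted with CBr4/PPh3 into the allylic bromide tert-butyl{[(2E,6E)-8-bromo-3,7-dimethylocta-2,6-dien-1-yl]oxy}dimethylsilane F6. The trianion of F5 (n-BuLi, 3 equiv, THF/DMPU, −78 °C) is C-alkylated with F6 to give (3S,6E,10E)-12-(tert-butyldimethylsilyloxy)-2,6,10-trimethyl-4-(phenylsulfonyl)dodeca-6,10-diene-2,3-diol F7. Reductive desulfonylation (Na/Hg, Na2HPO4, MeOH, −20 °C) then gives 12.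

Further compounds
F1 | step 14 | 26-hydroxy-21β-(trimethylsilyloxy)serrat-14-en-3-one | CC1(C)C(=O)CC[C@@]2(C)[C@H]1CC[C@@]1(CO)CC3=CC[C@H]4C(C)(C)[C@H](O[Si](C)(C)C)CC[C@]4(C)[C@H]3CC[C@@H]12
F2 | step 13 | 11-bromo-8α,12-epoxydriman-3β-ol | CC1(C)[C@@H](O)CC[C@@]2(C)[C@H]1CC[C@]1(CO1)[C@@H]2CBr
F3 | step 13 | [3α-(trimethylsilyloxy)drim-8(12)-en-11-yl]magnesium bromide | CC1(C)[C@H](O[Si](C)(C)C)CC[C@@]2(C)[C@H]1CCC(=C)[C@@H]2C[Mg]Br
F4 | step 13 | 8α,26-epoxy-21β-(trimethylsilyloxy)onocer-14(27)-en-3β-ol | CC1(C)[C@@H](O)CC[C@@]2(C)[C@H]1CC[C@]1(CO1)[C@@H]2CC[C@H]1C(=C)CC[C@H]2C(C)(C)[C@H](O[Si](C)(C)C)CC[C@]12C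
F5 | step 5 | (2S)-3-methyl-1-(phenylsulfonyl)butane-2,3-diol | CC(C)(O)[C@H](O)CS(=O)(=O)c1ccccc1
F6 | step 5 | tert-butyl{[(2E,6E)-8-bromo-3,7-dimethylocta-2,6-dien-1-yl]oxy}dimethylsilane | BrC/C(C)=C/CC/C(C)=C/CO[Si](C)(C)C(C)(C)C
F7 | step 5 | (3S,6E,10E)-12-(tert-butyldimethylsilyloxy)-2,6,10-trimethyl-4-(phenylsulfonyl)dodeca-6,10-diene-2,3-diol, both C4 epimers | CC(C)(O)[C@H](O)C(C/C(C)=C/CC/C(C)=C/CO[Si](C)(C)C(C)(C)C)S(=O)(=O)c1ccccc1
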